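**Retrosynthetic overview**

- Last C–C bond, pyrone C3 to the allylic CH2: Tsuji–Trost allylation of purchased 4-hydroxy-6-methyl-2-pyrone with the primary allylic carbonate of the complete hydroxy-terpenoid; the pyrone ring is never built.
- Ring-CH2–CH2 bond of the side chain: alkylation of the ring α-sulfonyl carbanion with an (E,E)-8-bromogeranyl silyl ether, then reductive removal of the sulfone.
- The cyclohexane, the only ring that is built, is closed in one flask by an asymmetric [3+3] annulation of (E)-2,2-dimethyl-4-(phenylsulfonyl)but-3-enal with (3-bromobut-3-enyl)[(trimethylsilyl)methyl]zinc. The ring CH2–CH(OH) bond comes from catalytic asymmetric alkyl transfer; the C(=CH2)–CH(ring) bond from 6-exo vinyl-radical closure.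
- Enabling feature: the ring is a 4-methylidenecyclohexan-1-ol whose carbinol CH and side-chain-bearing CH both flank the quaternary CMe2 carbon. One half is therefore a non-enolisable aldehyde with a β,γ-alkene; the other half (C=CH2, CH2, CH2) is a 3-bromobut-3-en-1-yl unit whose vinyl radical has no 1,5-hydrogen.
- Order of ring formation: cyclohexane only (step 5).

Key step: step 5

Assumption: the (1R,2R)-bis(triflamide)–titanium catalyst is taken to deliver the alkyl group to the Si face of the aldehyde, as it usually does with α-branched aliphatic aldehydes; if the sense proves opposite, the (1S,2S)-ligand is used instead.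

**Route**

Step 1
Reactants: 1 3-hydroxy-2,2-dimethylpropanal (hydroxypivaldehyde, used as its commercial dimer); 2 diethyl [(phenylsulfonyl)methyl]phosphonate
Product: 3 (E)-2,2-dimethyl-4-(phenylsulfonyl)but-3-en-1-ol
Conditions: LiCl, DBU, MeCN, rt
Reagents that add atoms: none
Why: Horner–Wadsworth–Emmons olefination of the non-enolisable aldehyde, released from its dimer under the mildly basic conditions, with the sulfonyl-stabilised phosphonate anion should give the E-vinyl sulfone; no stereocentre is formed.

Step 2
Reactants: 3 (E)-2,2-dimethyl-4-(phenylsulfonyl)but-3-en-1-ol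
Product: 4 (E)-2,2-dimethyl-4-(phenylsulfonyl)but-3-enal
Conditions: Dess–Martin periodinane, CH2Cl2, rt
Reagents that add atoms: none
Why: Dess–Martin oxidation of the neopentyl-type primary alcohol should stop at the aldehyde, which has no α-hydrogen and so can neither enolise nor move its double bond into conjugation.

Step 3
Reactants: 5 3-bromobut-3-en-1-ol
Product: 6 2-bromo-4-iodobut-1-ene
Conditions: I2, PPh3, imidazole, CH2Cl2, 0 °C
Reagents that add atoms: iodine II
Why: Appel-type iodination of the unhindered primary alcohol proceeds by SN2 displacement of the oxyphosphonium group and leaves the vinyl bromide untouched.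

Step 4
Reactants: 6 2-bromo-4-iodobut-1-ene
Product: 8 (3-bromobut-3-en-1-yl)[(trimethylsilyl)methyl]zinc (toluene solution, used at once), via alkylzinc iodide 7 (not isolated)
Conditions: Zn dust (activated with BrCH2CH2Br and TMSCl), THF, 35 °C; solution decanted from excess zinc; Me3SiCH2Li, −78 to 0 °C; THF removed in vacuo, toluene added, LiI filtered off
Reagents that add atoms: zinc [Zn]; (trimethylsilyl)methyllithium [Li]C[Si](C)(C)C
Why: Oxidative insertion of activated zinc is far faster into the primary C–I bond than into the alkenyl C–Br bond, and salt metathesis of the alkylzinc iodide with (trimethylsilyl)methyllithium should give the mixed diorganozinc, in which Me3SiCH2 is a non-transferable ligand so that the single 3-bromobut-3-enyl group is the one delivered.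

Step 5
Reactants: 4 (E)-2,2-dimethyl-4-(phenylsulfonyl)but-3-enal; 8 (3-bromobut-3-en-1-yl)[(trimethylsilyl)methyl]zinc
Product: 10 (1S,3R)-2,2-dimethyl-4-methylidene-3-[(phenylsulfonyl)methyl]cyclohexan-1-ol, via bromo-dienol sulfone 9 (not isolated)
Conditions: Ti(OiPr)4 (2 equiv), (1R,2R)-N,N′-bis(trifluoromethanesulfonyl)cyclohexane-1,2-diamine (8 mol %), toluene, −20 °C; then i-PrOH; then Bu3SnH, AIBN (cat.), 80 °C, slow addition, same flask
Reagents that add atoms: none
Why: The mixed diorganozinc transfers its 3-bromobut-3-enyl group, and not the Me3SiCH2 group, to the aldehyde carbon inside the chiral titanium bis(sulfonamide) complex (catalytic asymmetric organozinc 1,2-addition), which forms the CH2–CH(OH) bond and should set the carbinol centre as S by Si-face delivery; after protonolysis of the zinc species, Bu3Sn• abstracts bromine from the 2-bromoalkene and the vinyl radical adds to the β-carbon of the vinyl sulfone, which forms the C(=CH2)–CH bond and leaves the exocyclic methylidene in place before the α-sulfonyl radical takes hydrogen from Bu3SnH. The closest known reaction types are the titanium/bis(triflamide)-catalysed addition of functionalised mixed (trimethylsilyl)methyl alkylzincs to α-branched aliphatic aldehydes and the tin-hydride vinyl-radical cyclisation of 2-bromo-1-alkenes onto electron-poor alkenes, merged here as a one-flask [3+3] annulation with a bifunctional three-carbon reagent. The ring closes in the 6-exo-trig mode. The ring CH centre is controlled by the carbinol centre through a chair transition state in which the oxygen substituent and the sulfonylvinyl arm are both equatorial beside the CMe2 group, which should give the 1,3-cis (1S,3R) product. The step needs chemoselective alkyl transfer to the aldehyde (vinyl sulfone and vinyl bromide are inert to the organozinc without copper), 6-exo over 7-endo closure (secured by the polarisation of the vinyl sulfone), and cyclisation ahead of reduction or hydrogen shift (secured by slow tin hydride addition and by the quaternary CMe2 carbon, which removes any 1,5-hydrogen).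

Step 6
Reactants: 10 (1S,3R)-2,2-dimethyl-4-methylidene-3-[(phenylsulfonyl)methyl]cyclohexan-1-ol
Product: 11 tert-butyl({(1S,3R)-2,2-dimethyl-4-methylidene-3-[(phenylsulfonyl)methyl]cyclohexyl}oxy)dimethylsilane
Conditions: TBSOTf, 2,6-lutidine, CH2Cl2, 0 °C
Reagents that add atoms: tert-butyldimethylsilyl trifluoromethanesulfonate CC(C)(C)[Si](C)(C)OS(=O)(=O)C(F)(F)F
Why: Silylation with the reactive silyl triflate should protect the hindered secondary alcohol so that only the sulfone α-carbon is deprotonated later; no stereocentre is touched.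

Step 7
Reactants: 12 geraniol
Product: 13 tert-butyl{[(2E)-3,7-dimethylocta-2,6-dien-1-yl]oxy}dimethylsilane
Conditions: TBSCl, imidazole, DMF, rt
Reagents that add atoms: tert-butyldimethylsilyl chloride CC(C)(C)[Si](C)(C)Cl
Why: Standard imidazole-promoted silylation of the primary allylic alcohol gives a base-stable ether for the carbanion chemistry to come.

Step 8
Reactants: 13 tert-butyl{[(2E)-3,7-dimethylocta-2,6-dien-1-yl]oxy}dimethylsilane
Product: 14 (2E,6E)-8-{[tert-butyl(dimethyl)silyl]oxy}-2,6-dimethylocta-2,6-dien-1-ol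
Conditions: SeO2 (cat.), t-BuOOH, CH2Cl2, rt
Reagents that add atoms: selenium dioxide O=[Se]=O (oxygen transfer, catalytic); tert-butyl hydroperoxide CC(C)(C)OO (stoichiometric oxygen source)
Why: Riley allylic oxidation (ene reaction, then [2,3]-sigmatropic shift) attacks the more electron-rich terminal alkene at its E-methyl group and should give the (E)-allylic alcohol.

Step 9
Reactants: 14 (2E,6E)-8-{[tert-butyl(dimethyl)silyl]oxy}-2,6-dimethylocta-2,6-dien-1-ol
Product: 15 {[(2E,6E)-8-bromo-3,7-dimethylocta-2,6-dien-1-yl]oxy}(tert-butyl)dimethylsilane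
Conditions: CBr4, PPh3, CH2Cl2, −20 °C
Reagents that add atoms: tetrabromomethane BrC(Br)(Br)Br
Why: Appel bromination of the primary allylic alcohol under neutral conditions should keep the alkene geometry and the silyl ether.

Step 10
Reactants: 11 tert-butyl({(1S,3R)-2,2-dimethyl-4-methylidene-3-[(phenylsulfonyl)methyl]cyclohexyl}oxy)dimethylsilane; 15 {[(2E,6E)-8-bromo-3,7-dimethylocta-2,6-dien-1-yl]oxy}(tert-butyl)dimethylsilane
Product: 16 tert-butyl({(1S,3R)-3-[(3E,7E)-9-{[tert-butyl(dimethyl)silyl]oxy}-3,7-dimethyl-1-(phenylsulfonyl)nona-3,7-dien-1-yl]-2,2-dimethyl-4-methylidenecyclohexyl}oxy)dimethylsilane (both epimers at the sulfone-bearing carbon)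
Conditions: n-BuLi, THF–DMPU, −78 °C; then 15, −78 to −20 °C
Reagents that add atoms: none
Why: Alkylation of the lithiated sulfone by SN2 attack on the primary allylic bromide joins ring and chain; the new stereocentre at the sulfone carbon is removed in the next step and the ring centres are not acidic.

Step 11
Reactants: 16 the coupled sulfone (both epimers)
Product: 17 tert-butyl({(1S,3R)-3-[(3E,7E)-9-{[tert-butyl(dimethyl)silyl]oxy}-3,7-dimethylnona-3,7-dien-1-yl]-2,2-dimethyl-4-methylidenecyclohexyl}oxy)dimethylsilane
Conditions: Na(Hg) (5 %), Na2HPO4, MeOH–THF, −20 °C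
Reagents that add atoms: none
Why: Buffered sodium-amalgam reductive desulfonylation cleaves the alkyl C–S bond by electron transfer and protonation; the sulfone is homoallylic, not allylic, so alkene position and geometry should be kept.

Step 12
Reactants: 17 the bis-silyl ether
Product: 18 (1S,3R)-3-[(3E,7E)-9-hydroxy-3,7-dimethylnona-3,7-dien-1-yl]-2,2-dimethyl-4-methylidenecyclohexan-1-ol
Conditions: TBAF, THF, 50 °C
Reagents that add atoms: none
Why: Fluoride-mediated desilylation removes both silyl ethers in one operation without touching the alkenes or the stereocentres.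

Step 13
Reactants: 18 (1S,3R)-3-[(3E,7E)-9-hydroxy-3,7-dimethylnona-3,7-dien-1-yl]-2,2-dimethyl-4-methylidenecyclohexan-1-ol
Product: 19 (2E,6E)-9-[(1R,3S)-3-hydroxy-2,2-dimethyl-6-methylidenecyclohexyl]-3,7-dimethylnona-2,6-dien-1-yl methyl carbonate
Conditions: ClCO2Me, pyridine, CH2Cl2, −20 °C
Reagents that add atoms: methyl chloroformate COC(=O)Cl
Why: Acylation should occur selectively at the unhindered primary allylic hydroxyl, because the ring hydroxyl is secondary and flanked by the quaternary carbon.

Step 14
Reactants: 19 the allylic methyl carbonate; 20 4-hydroxy-6-methyl-2H-pyran-2-one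
Product: 21 sartorypyrone D, 4-hydroxy-3-{(2E,6E)-9-[(1R,3S)-3-hydroxy-2,2-dimethyl-6-methylidenecyclohexyl]-3,7-dimethylnona-2,6-dien-1-yl}-6-methyl-2H-pyran-2-one
Conditions: Pd(PPh3)4 (5 mol %), THF, 40 °C, excess 20
Reagents that add atoms: none
Why: In this Tsuji–Trost allylation the carbonate ionises to a π-allyl palladium complex and methoxide, and the soft C3 carbon of the deprotonated pyrone should attack the unsubstituted allyl terminus to give the linear E product under neutral conditions.

**Compound list**

1 | 3-hydroxy-2,2-dimethylpropanal | OCC(C)(C)C=O | starting material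
2 | diethyl [(phenylsulfonyl)methyl]phosphonate | CCOP(=O)(OCC)CS(=O)(=O)c1ccccc1 | starting material
3 | (E)-2,2-dimethyl-4-(phenylsulfonyl)but-3-en-1-ol | OCC(C)(C)/C=C/S(=O)(=O)c1ccccc1 | intermediate
4 | (E)-2,2-dimethyl-4-(phenylsulfonyl)but-3-enal | O=CC(C)(C)/C=C/S(=O)(=O)c1ccccc1 | intermediate
5 | 3-bromobut-3-en-1-ol | C=C(Br)CCO | starting material
6 | 2-bromo-4-iodobut-1-ene | C=C(Br)CCI | intermediate
7 | (3-bromobut-3-en-1-yl)zinc iodide | C=C(Br)CC[Zn]I | intermediate
8 | (3-bromobut-3-en-1-yl)[(trimethylsilyl)methyl]zinc | C=C(Br)CC[Zn]C[Si](C)(C)C | intermediate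
9 | (1E,4S)-7-bromo-3,3-dimethyl-1-(phenylsulfonyl)octa-1,7-dien-4-ol | C=C(Br)CC[C@H](O)C(C)(C)/C=C/S(=O)(=O)c1ccccc1 | intermediate
10 | (1S,3R)-2,2-dimethyl-4-methylidene-3-[(phenylsulfonyl)methyl]cyclohexan-1-ol | C=C1CC[C@H](O)C(C)(C)[C@@H]1CS(=O)(=O)c1ccccc1 | intermediate
11 | tert-butyl({(1S,3R)-2,2-dimethyl-4-methylidene-3-[(phenylsulfonyl)methyl]cyclohexyl}oxy)dimethylsilane | C=C1CC[C@H](O[Si](C)(C)C(C)(C)C)C(C)(C)[C@@H]1CS(=O)(=O)c1ccccc1 | intermediate
12 | geraniol, (2E)-3,7-dimethylocta-2,6-dien-1-ol | CC(C)=CCC/C(C)=C/CO | starting material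
13 | tert-butyl{[(2E)-3,7-dimethylocta-2,6-dien-1-yl]oxy}dimethylsilane | CC(C)=CCC/C(C)=C/CO[Si](C)(C)C(C)(C)C | intermediate
14 | (2E,6E)-8-{[tert-butyl(dimethyl)silyl]oxy}-2,6-dimethylocta-2,6-dien-1-ol | OC/C(C)=C/CC/C(C)=C/CO[Si](C)(C)C(C)(C)C | intermediate
15 | {[(2E,6E)-8-bromo-3,7-dimethylocta-2,6-dien-1-yl]oxy}(tert-butyl)dimethylsilane | BrC/C(C)=C/CC/C(C)=C/CO[Si](C)(C)C(C)(C)C | intermediate
16 | tert-butyl({(1S,3R)-3-[(3E,7E)-9-{[tert-butyl(dimethyl)silyl]oxy}-3,7-dimethyl-1-(phenylsulfonyl)nona-3,7-dien-1-yl]-2,2-dimethyl-4-methylidenecyclohexyl}oxy)dimethylsilane, both epimers at the sulfone carbon | C=C1CC[C@H](O[Si](C)(C)C(C)(C)C)C(C)(C)[C@@H]1C(C/C(C)=C/CC/C(C)=C/CO[Si](C)(C)C(C)(C)C)S(=O)(=O)c1ccccc1 | intermediate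
17 | tert-butyl({(1S,3R)-3-[(3E,7E)-9-{[tert-butyl(dimethyl)silyl]oxy}-3,7-dimethylnona-3,7-dien-1-yl]-2,2-dimethyl-4-methylidenecyclohexyl}oxy)dimethylsilane | C=C1CC[C@H](O[Si](C)(C)C(C)(C)C)C(C)(C)[C@@H]1CC/C(C)=C/CC/C(C)=C/CO[Si](C)(C)C(C)(C)C | intermediate
18 | (1S,3R)-3-[(3E,7E)-9-hydroxy-3,7-dimethylnona-3,7-dien-1-yl]-2,2-dimethyl-4-methylidenecyclohexan-1-ol | C=C1CC[C@H](O)C(C)(C)[C@@H]1CC/C(C)=C/CC/C(C)=C/CO | intermediate
19 | (2E,6E)-9-[(1R,3S)-3-hydroxy-2,2-dimethyl-6-methylidenecyclohexyl]-3,7-dimethylnona-2,6-dien-1-yl methyl carbonate | C=C1CC[C@H](O)C(C)(C)[C@@H]1CC/C(C)=C/CC/C(C)=C/COC(=O)OC | intermediate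
20 | 4-hydroxy-6-methyl-2H-pyran-2-one | Cc1cc(O)cc(=O)o1 | starting material
21 | sartorypyrone D | C=C1CC[C@H](O)C(C)(C)[C@@H]1CC/C(C)=C/CC/C(C)=C/Cc1c(O)cc(C)oc1=O | target

**Step count and risks**

Total step count: 14. Longest linear sequence: 9 steps (steps 1, 2, 5, 6, 10, 11, 12, 13, 14).

Most likely to fail, step 5: alkyl transfer to the hindered neopentyl-type aldehyde may be slow or poorly face-selective, and lithium iodide carried over from the reagent preparation may erode the enantioselectivity. The zinc and titanium residues may also disturb the radical chain, so that the vinyl radical is reduced before it cyclises or closes with poor facial selectivity. The fallback separates bond formation from stereocontrol and sets out from 4 and 8. Addition promoted by Ti(OiPr)4 with the racemic bis(triflamide) ligand gives the racemic bromo-dienol F1, which is oxidised with Dess–Martin periodinane to the bromo-dienone F2. Corey–Bakshi–Shibata reduction ((R)-methyl oxazaborolidine, catecholborane, −78 °C) differentiates the tertiary-alkyl side from the CH2 side of the ketone and should give 9, now isolated and purified. A separate tin-hydride vinyl-radical cyclisation (Bu3SnH, AIBN, benzene, 80 °C, syringe pump) on pure 9 comes back to the route at 10.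

Second, step 14: the ambident pyrone may be allylated on oxygen or twice at C3, the nucleophile may attack the substituted allyl terminus, and π–σ–π isomerisation of the allyl–palladium intermediate may erode the E geometry of the adjacent trisubstituted alkene. The fallback builds the pyrone instead of allylating it and sets out from 18. Appel bromination at the primary allylic hydroxyl (CBr4, PPh3, −30 °C) gives the allylic bromide F3, and SN2 alkylation of the sodium enolate of ethyl acetoacetate gives the 2-substituted acetoacetate F4. γ-Acylation of its dianion (LDA in excess, which also covers the ring alkoxide, then N-methoxy-N-methylacetamide) gives the 3,5-dioxo ester F5. Lactonisation with DBU in hot toluene comes back to the route at 21.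

Third, step 8: the allylic oxidation may run on to the enal, attack other allylic positions or stall at partial conversion. The fallback replaces C–H oxidation by cleavage and olefination and sets out from 13. Epoxidation of the more electron-rich terminal alkene (mCPBA, −20 °C) gives the epoxide F6, and periodic acid cleavage at 0 °C gives the aldehyde F7. Wittig reaction with ethyl 2-(triphenylphosphoranylidene)propanoate gives the E-enoate F8, and DIBAL reduction comes back to the route at 14.

**Further compounds**

F1 | step 5 | rac-(1E)-7-bromo-3,3-dimethyl-1-(phenylsulfonyl)octa-1,7-dien-4-ol | C=C(Br)CCC(O)C(C)(C)/C=C/S(=O)(=O)c1ccccc1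
F2 | step 5 | (1E)-7-bromo-3,3-dimethyl-1-(phenylsulfonyl)octa-1,7-dien-4-one | C=C(Br)CCC(=O)C(C)(C)/C=C/S(=O)(=O)c1ccccc1
F3 | step 14 | (1S,3R)-3-[(3E,7E)-9-bromo-3,7-dimethylnona-3,7-dien-1-yl]-2,2-dimethyl-4-methylidenecyclohexan-1-ol | C=C1CC[C@H](O)C(C)(C)[C@@H]1CC/C(C)=C/CC/C(C)=C/CBr
F4 | step 14 | ethyl (4E,8E)-2-acetyl-11-[(1R,3S)-3-hydroxy-2,2-dimethyl-6-methylidenecyclohexyl]-5,9-dimethylundeca-4,8-dienoate (both epimers at C2) | C=C1CC[C@H](O)C(C)(C)[C@@H]1CC/C(C)=C/CC/C(C)=C/CC(C(C)=O)C(=O)OCC
F5 | step 14 | ethyl (4E,8E)-11-[(1R,3S)-3-hydroxy-2,2-dimethyl-6-methylidenecyclohexyl]-5,9-dimethyl-2-(3-oxobutanoyl)undeca-4,8-dienoate (both epimers at C2) | C=C1CC[C@H](O)C(C)(C)[C@@H]1CC/C(C)=C/CC/C(C)=C/CC(C(=O)CC(C)=O)C(=O)OCC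
F6 | step 8 | tert-butyl{[(2E)-5-(3,3-dimethyloxiran-2-yl)-3-methylpent-2-en-1-yl]oxy}dimethylsilane (racemic) | CC1(C)OC1CC/C(C)=C/CO[Si](C)(C)C(C)(C)C
F7 | step 8 | (4E)-6-{[tert-butyl(dimethyl)silyl]oxy}-4-methylhex-4-enal | O=CCC/C(C)=C/CO[Si](C)(C)C(C)(C)C
F8 | step 8 | ethyl (2E,6E)-8-{[tert-butyl(dimethyl)silyl]oxy}-2,6-dimethylocta-2,6-dienoate | CCOC(=O)/C(C)=C/CC/C(C)=C/CO[Si](C)(C)C(C)(C)C
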